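The data stem from a simulated flask with constants of no real substance, and the scatter is random.

Saturday's run ends at 50.1% L in L plus Z, and I plan the fed flasks from this share and one early reading.

| setting | Saturday's | Monday's | Friday's | Sunday's | north | north-east | south |
|---|---|---|---|---|---|---|---|
| X | 0.010 M | 0.0067 M | 0.015 M | 0.010 M | 0.010 M (fed, over 15 min) | 0.010 M | 0.010 M |
| Q | 0.025 M | 0.025 M | 0.025 M | 0.038 M | 0.0250 M | 0.0250 M (fed, over 15 min) | 0.0250 M |
| remark | run made earlier | run made earlier | run made earlier | run made earlier | all else is in the flask from the start; the feed brings no volume worth counting | all else is in the flask from the start; the feed brings no volume worth counting | everything together at the start |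
| time |  |  |  |  | 40 min | 40 min | 40 min |

| run | time / min | L / % | Z / % |
|---|---|---|---|
| Saturday's | 5.00 | 39.8 | 48.3 |
| Saturday's | 10.0 | 47.8 | 50.4 |
| Saturday's | 15.0 | 49.2 | 49.9 |
| Saturday's | 20.0 | 51.0 | 49.2 |
| Saturday's | 25.0 | 50.8 | 50.6 |
| Monday's | 10.0 | 55.2 | 40.6 |
| Monday's | 20.0 | 58.8 | 39.4 |
| Monday's | 30.0 | 58.3 | 39.9 |
| Monday's | 40.0 | 58.5 | 39.5 |
| Monday's | 50.0 | 60.5 | 43.0 |
| Friday's | 4.00 | 30.2 | 55.8 |
| Friday's | 12.0 | 37.1 | 59.2 |
| Friday's | 20.0 | 41.0 | 57.1 |
| Friday's | 30.0 | 40.2 | 59.6 |
| Friday's | 50.0 | 42.0 | 58.1 |
| Sunday's | 4.00 | 51.2 | 40.7 |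
| Sunday's | 8.00 | 57.5 | 39.0 |
| Sunday's | 15.0 | 59.9 | 40.3 |
| Sunday's | 25.0 | 60.8 | 38.9 |
| Sunday's | 50.0 | 59.6 | 39.6 |

(readings scatter by 1 percentage point)

- percent here means X units held: one Z counts as two
- a reading or a percentage of L counts all its forms, free or not

- the flask that comes out highest in share of L in L plus Z, or "all alike" when all lie within 1.5 percentage points (north / north-east / south / all alike)
- share of L in L plus Z at the end, north
- share of L in L plus Z at the end, north-east
- share of L in L plus Z at the end, south

I read the tables through late lines, in decadic logarithms: log(L/Z) plus log(X/Q), with X/Q as charged. That sum is −0.396 for Saturday, −0.401 for Monday's fourth line, −0.363 for Friday and −0.402 for Sunday. So in these readings L/Z falls nearly in inverse proportion to X/Q.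

I take this as two exits for X: aX through Q, with a a pseudo-first-order constant at the charged Q, and bX·X towards Z. With Xc the charge and u = bXc/a, the share for a flask charged all at once is the natural logarithm of one plus u, divided by u. Saturday's share then gives u = 2.50. Saturday's first line reads, by difference, 11.9% of X left, which I read as a = 0.227 min⁻¹; both u and a carry the scatter of the readings.

South repeats Saturday's recipe, so I expect 50.1%. For north, I estimate X as the level at which the feed f = Xc/t (t the feed time) equals aX + bX·X. With y = bX/a, y plus y squared equals the feed number φ = u/(at), the feed's pull on X against the exit through Q. Here φ = 0.734, y = 0.492, and the share, the reciprocal of one plus y, is 67.0%.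

In north-east, the first half-life of X by the exit towards Z alone, from the charge of X, 1/(ua) = 1.76 min, is shorter than the feed 15 min, and by then 11.7% of Q is in, so I put north-east under south.

The forecast names north, with north 71%, north-east 21% and south 50%; for north it says that the “slow X feed holds X near 0.002 M”. My north is lower, but the order is the same.

The flasks give north 69.7%, north-east 20.3% and south 50.3%, so north is highest.

    X + Q → G + L (k = 0.210 M⁻¹ s⁻¹)
    Q + G ⇌ E, settled at all times (K = 2100 M⁻¹)
    2 X → Z (k = 0.580 M⁻¹ s⁻¹)
    X + L ⇌ D, settled at all times (K = 33.0 M⁻¹)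

At 40.0 min, north holds E at 0.00665 M, free Q at 45.7% of its charge and D at 0.202% of the X charged, none of them in φ, and φ's share lies 2.7 percentage points below that flask. For a neighbour of north charged with 0.010 M of Q, I take a in proportion to the Q charged, which multiplies φ by 6.25, to 4.59. For this neighbour, y is 1.70 and the reckoned share 37.0%. That flask gives 37.4%.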